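**Plan**

1. The retrosynthesis first strips the periphery: C8–C14 is cut (CO onto a C7=C8 enol triflate), then C13–C15 (Grignard reagent onto an amide), then C9–C11 (Michael addition of a C9 β-keto ester to methyl acrylate), and the C18 acid is taken back to a silyl ether.
2. What makes the key step possible is the trans-fused ring A/ring B core: C4 carries an axial methyl and an equatorial oxidised carbon (C18), C5–H and the C10 methyl are trans, and C8 is a carbonyl-derived carbon beside C9. This is the pattern that a chair–chair cyclisation of an (E)-geranyl-type epoxy-ene chain ending in a C8/C9 β-keto ester leaves behind.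
3. The core is therefore cut at C4–C5 and C9–C10 to an acyclic epoxy β-keto ester, which is cut at C6–C7 into an epoxy allylic bromide (from geranyl acetate) and the dianion of methyl acetoacetate.
4. Forward, the chain is assembled linearly (steps 1–6), ring A and then ring B close in one cationic cascade (step 7), and steps 8–17 add C11–C13, remove the C9 ester and the C3 oxygen, and install the isopropyl ketone and both carboxyl groups.
5. One Sharpless epoxidation sets C3; C4, C5 and C10 follow from it through the chair–chair transition state and the (E)-alkene geometries, C9 is set by protonation to the equatorial side chain, and the C3 oxygen is removed once it has done its work.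

Key step: step 7

Remark on the chemistry: locants in the bicyclic compounds follow abietane numbering (ring A = C1–C5 and C10; ring B = C5–C10; C18 = the 4α carbon; C19 = the 4β methyl; C20 = the 10β methyl; C11–C13 = the chain on C9; C14 = the carboxyl carbon on C8). α and β are used as in steroids, with the C10 methyl β. "Decalin" and "octalin" names refer to this numbering, and all bicyclic compounds are trans-fused (5α-H, 10β-CH3). β-Keto esters are drawn as keto tautomers although they will be partly enolised.

**Step 1**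
Reactants: 1 geranyl acetate
Product: 2 (2E,6E)-8-hydroxy-3,7-dimethylocta-2,6-dien-1-yl acetate
Conditions: SeO2 (cat.), tBuOOH, salicylic acid (cat.), CH2Cl2, rt
Reagents that add atoms: tert-butyl hydroperoxide, CC(C)(C)OO (oxygen, relayed by catalytic SeO2, O=[Se]=O)
Why: Catalytic SeO2 allylic oxidation (Riley oxidation with tBuOOH as terminal oxidant) proceeds by an ene reaction and [2,3]-sigmatropic shift at the electron-rich distal trisubstituted alkene and is known to select the (E)-methyl group, the proximal alkene being deactivated by the allylic acetate.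

**Step 2**
Reactants: 2 (2E,6E)-8-hydroxy-3,7-dimethylocta-2,6-dien-1-yl acetate
Product: 3 (2E)-5-[(2S,3S)-3-(hydroxymethyl)-3-methyloxiran-2-yl]-3-methylpent-2-en-1-yl acetate
Conditions: Ti(OiPr)4 (cat.), L-(+)-diethyl tartrate (cat.), tBuOOH, 4 Å MS, CH2Cl2, −20 °C
Reagents that add atoms: tert-butyl hydroperoxide, CC(C)(C)OO
Why: Sharpless asymmetric epoxidation of the (E)-2-methyl allylic alcohol with the L-(+)-tartrate ligand should deliver oxygen to the face that gives the (2S,3S)-epoxide, which sets the future C3 centre and the epoxide carbon that becomes C4, while the alkene that lacks a free hydroxyl is left alone.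

**Step 3**
Reactants: 3 (2E)-5-[(2S,3S)-3-(hydroxymethyl)-3-methyloxiran-2-yl]-3-methylpent-2-en-1-yl acetate
Product: 4 (2E)-5-[(2S,3S)-3-(tert-butyldiphenylsilyloxymethyl)-3-methyloxiran-2-yl]-3-methylpent-2-en-1-yl acetate
Conditions: TBDPSCl, imidazole, DMF, 0 °C → rt
Reagents that add atoms: tert-butyl(chloro)diphenylsilane, CC(C)(C)[Si](Cl)(c1ccccc1)c1ccccc1
Why: Imidazole-promoted silylation of the primary alcohol gives a robust silyl ether that should later withstand the Lewis acid, hot wet DMSO, strong base and organomagnesium reagents.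

**Step 4**
Reactants: 4 (2E)-5-[(2S,3S)-3-(tert-butyldiphenylsilyloxymethyl)-3-methyloxiran-2-yl]-3-methylpent-2-en-1-yl acetate
Product: 5 (2E)-5-[(2S,3S)-3-(tert-butyldiphenylsilyloxymethyl)-3-methyloxiran-2-yl]-3-methylpent-2-en-1-ol
Conditions: K2CO3 (cat.), MeOH, 0 °C → rt
Reagents that add atoms: none
Why: Carbonate-catalysed transesterification with methanol removes the acetate under conditions to which the trisubstituted epoxide and the silyl ether are inert.

**Step 5**
Reactants: 5 (2E)-5-[(2S,3S)-3-(tert-butyldiphenylsilyloxymethyl)-3-methyloxiran-2-yl]-3-methylpent-2-en-1-ol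
Product: 7 (2E)-1-bromo-5-[(2S,3S)-3-(tert-butyldiphenylsilyloxymethyl)-3-methyloxiran-2-yl]-3-methylpent-2-ene, via allylic mesylate 6 (not isolated)
Conditions: MsCl, Et3N, THF, −40 °C; then LiBr, THF, 0 °C
Reagents that add atoms: lithium bromide, [Li+].[Br-] (methanesulfonyl chloride, CS(=O)(=O)Cl, enters only the intermediate 6)
Why: Mesylation followed by SN2 displacement with bromide (Finkelstein-type exchange) converts the allylic alcohol into the bromide without the protic acid that would open the epoxide, and the (E)-geometry is retained.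

**Step 6**
Reactants: 7 (2E)-1-bromo-5-[(2S,3S)-3-(tert-butyldiphenylsilyloxymethyl)-3-methyloxiran-2-yl]-3-methylpent-2-ene; 8 methyl acetoacetate
Product: 10 methyl (6E)-9-[(2S,3S)-3-(tert-butyldiphenylsilyloxymethyl)-3-methyloxiran-2-yl]-7-methyl-3-oxonon-6-enoate, via methyl acetoacetate dianion 9 (not isolated)
Conditions: 8, NaH, THF, 0 °C; n-BuLi, 0 °C; then 7, 0 °C; aq. NH4Cl
Reagents that add atoms: none
Why: γ-Alkylation of the acetoacetate dianion with the primary allylic bromide is a fast SN2 reaction at the more nucleophilic terminal carbon and should be much faster than any attack on the hindered epoxide.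

**Step 7**
Reactants: 10 methyl (6E)-9-[(2S,3S)-3-(tert-butyldiphenylsilyloxymethyl)-3-methyloxiran-2-yl]-7-methyl-3-oxonon-6-enoate
Product: 11 methyl 4α-(tert-butyldiphenylsilyloxymethyl)-3β-hydroxy-4β,10β-dimethyl-8-oxo-5α-decalin-9β-carboxylate
Conditions: MeAlCl2 (3 equiv), CH2Cl2, −78 → −20 °C; then 1 M HCl
Reagents that add atoms: none
Why: MeAlCl2 should first convert the β-keto ester into its chelated chloroaluminium enolate and then activate the epoxide, whose tertiary C4–O bond ionises as the (E)-C5=C10 alkene attacks C4 anti to the departing oxygen and the enol carbon C9 captures the developing C10 cation in the same chair–chair array, so that C4–C5 and C9–C10 form in one cascade. The closest known reaction type is the Lewis-acid-promoted biomimetic epoxy-polyene bicyclisation terminated by a β-dicarbonyl enol. Ring A closes in 6-endo mode (both alkene carbons and both epoxide carbons end up in the ring), and ring B closes by 6-endo attack of the endocyclic enol on C10. C4 is set by inversion at the epoxide carbon, the substituent trans to the chain (CH2OSi) becoming equatorial α; C5 and C10 are set by anti addition across the (E)-alkene (5α-H, 10β-CH3); C3 is carried over unchanged as the equatorial 3β-oxygen; and C9 settles as the equatorial ester because it stays epimerisable. The step needs opening at C4 rather than C3, C- rather than O-capture by the terminator and a single absolute sense of folding, which should be secured by the tertiary versus secondary epoxide carbons, by the chelated enol, and by the Sharpless-derived C3 centre that places its C–O bond equatorial in the chair.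

**Step 8**
Reactants: 11 methyl 4α-(tert-butyldiphenylsilyloxymethyl)-3β-hydroxy-4β,10β-dimethyl-8-oxo-5α-decalin-9β-carboxylate; 12 methyl acrylate
Product: 13 methyl 4α-(tert-butyldiphenylsilyloxymethyl)-3β-hydroxy-9α-(3-methoxy-3-oxopropyl)-4β,10β-dimethyl-8-oxo-5α-decalin-9β-carboxylate
Conditions: 12, DBU (cat.), MeCN, rt
Reagents that add atoms: none
Why: Base-catalysed Michael addition of the doubly activated C9–H to the acrylate is thermodynamically favourable and should occur from the α-face, anti to the axial C10 methyl, the C9 configuration being of no consequence because it is reset in step 9.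

**Step 9**
Reactants: 13 methyl 4α-(tert-butyldiphenylsilyloxymethyl)-3β-hydroxy-9α-(3-methoxy-3-oxopropyl)-4β,10β-dimethyl-8-oxo-5α-decalin-9β-carboxylate
Product: 14 methyl 3-[4α-(tert-butyldiphenylsilyloxymethyl)-3β-hydroxy-4β,10β-dimethyl-8-oxo-5α-decalin-9β-yl]propanoate
Conditions: LiCl, H2O, DMSO, 150 °C
Reagents that add atoms: none
Why: In this Krapcho dealkoxycarbonylation chloride demethylates the activated β-keto ester, the carboxylate loses CO2, and protonation of the C8 enolate from the less hindered α-face (also the thermodynamic outcome at this epimerisable centre) should place the side chain equatorial (9α-H), the simple side-chain ester reacting much more slowly.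

**Step 10**
Reactants: 14 methyl 3-[4α-(tert-butyldiphenylsilyloxymethyl)-3β-hydroxy-4β,10β-dimethyl-8-oxo-5α-decalin-9β-yl]propanoate
Product: 15 methyl 3-[4α-(tert-butyldiphenylsilyloxymethyl)-3β-(imidazol-1-ylthiocarbonyloxy)-4β,10β-dimethyl-8-oxo-5α-decalin-9β-yl]propanoate
Conditions: 1,1'-thiocarbonyldiimidazole, DMAP (cat.), ClCH2CH2Cl, 80 °C
Reagents that add atoms: 1,1'-thiocarbonyldiimidazole, S=C(n1ccnc1)n1ccnc1
Why: Thioacylation of the hindered equatorial 3β-alcohol under DMAP catalysis gives the radical precursor for a Barton–McCombie deoxygenation under neutral conditions that spare the ketone and the ester.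

**Step 11**
Reactants: 15 methyl 3-[4α-(tert-butyldiphenylsilyloxymethyl)-3β-(imidazol-1-ylthiocarbonyloxy)-4β,10β-dimethyl-8-oxo-5α-decalin-9β-yl]propanoate
Product: 16 methyl 3-[4α-(tert-butyldiphenylsilyloxymethyl)-4β,10β-dimethyl-8-oxo-5α-decalin-9β-yl]propanoate
Conditions: Bu3SnH, AIBN (cat.), toluene, 110 °C
Reagents that add atoms: none
Why: In this Barton–McCombie radical deoxygenation the stannyl radical adds to sulfur, the secondary C3 radical fragments off and is reduced by Bu3SnH, which removes the stereocentre that was needed only to relay chirality.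

**Step 12**
Reactants: 16 methyl 3-[4α-(tert-butyldiphenylsilyloxymethyl)-4β,10β-dimethyl-8-oxo-5α-decalin-9β-yl]propanoate
Product: 18 methyl 3-[4α-(tert-butyldiphenylsilyloxymethyl)-4β,10β-dimethyl-8-(trifluoromethylsulfonyloxy)-5α-octal-7-en-9β-yl]propanoate, via potassium C7 enolate 17 (not isolated)
Conditions: KN(SiMe3)2, THF, −78 °C; then N-(5-chloropyridin-2-yl)bis(trifluoromethanesulfonyl)imide (Comins' reagent), −78 °C; aq. NH4Cl
Reagents that add atoms: N-(5-chloropyridin-2-yl)bis(trifluoromethanesulfonyl)imide, FC(F)(F)S(=O)(=O)N(c1ccc(Cl)cn1)S(=O)(=O)C(F)(F)F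
Why: Kinetic deprotonation with the bulky amide base should remove the accessible C7 hydrogen and not the hindered C9 methine or the less acidic ester α-hydrogens, and O-sulfonylation of the enolate at low temperature fixes the C7=C8 regiochemistry without touching C9.

**Step 13**
Reactants: 18 methyl 3-[4α-(tert-butyldiphenylsilyloxymethyl)-4β,10β-dimethyl-8-(trifluoromethylsulfonyloxy)-5α-octal-7-en-9β-yl]propanoate
Product: 19 3-[4α-(tert-butyldiphenylsilyloxymethyl)-4β,10β-dimethyl-8-(trifluoromethylsulfonyloxy)-5α-octal-7-en-9β-yl]-N-methoxy-N-methylpropanamide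
Conditions: MeNH(OMe)·HCl, iPrMgCl, THF, −20 °C
Reagents that add atoms: N,O-dimethylhydroxylamine hydrochloride, CNOC.Cl
Why: Aminolysis of the methyl ester by the chloromagnesium amide of N,O-dimethylhydroxylamine (Weinreb amide formation) stops at the chelated amide, and enol triflates are generally inert to organomagnesium reagents when no transition-metal catalyst is present.

**Step 14**
Reactants: 19 3-[4α-(tert-butyldiphenylsilyloxymethyl)-4β,10β-dimethyl-8-(trifluoromethylsulfonyloxy)-5α-octal-7-en-9β-yl]-N-methoxy-N-methylpropanamide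
Product: 20 1-[4α-(tert-butyldiphenylsilyloxymethyl)-4β,10β-dimethyl-8-(trifluoromethylsulfonyloxy)-5α-octal-7-en-9β-yl]-4-methylpentan-3-one
Conditions: iPrMgCl, THF, 0 °C; aq. NH4Cl
Reagents that add atoms: isopropylmagnesium chloride, CC(C)[Mg]Cl
Why: In this Weinreb ketone synthesis the Grignard reagent adds once to give a stable magnesium chelate that collapses to the isopropyl ketone only on work-up.

**Step 15**
Reactants: 20 1-[4α-(tert-butyldiphenylsilyloxymethyl)-4β,10β-dimethyl-8-(trifluoromethylsulfonyloxy)-5α-octal-7-en-9β-yl]-4-methylpentan-3-one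
Product: 21 18-(tert-butyldiphenylsilyloxy)-13-oxo-13,14-secoabiet-7-en-14-oic acid
Conditions: Pd(OAc)2 (cat.), PPh3 (cat.), CO (1 atm), KOAc, DMF–H2O, 60 °C; acidic work-up
Reagents that add atoms: carbon monoxide, [C-]#[O+]; water, O
Why: In this palladium-catalysed hydroxycarbonylation the enol triflate adds oxidatively to zerovalent palladium formed in situ, CO inserts and the acylpalladium is captured by water with acetate as base, which should give the C8 carboxylic acid with the alkene held at C7=C8.

**Step 16**
Reactants: 21 18-(tert-butyldiphenylsilyloxy)-13-oxo-13,14-secoabiet-7-en-14-oic acid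
Product: 22 18-hydroxy-13-oxo-13,14-secoabiet-7-en-14-oic acid
Conditions: Bu4NF (excess), THF, 50 °C; aq. NH4Cl
Reagents that add atoms: none
Why: Fluoride-mediated desilylation, driven by the strong Si–F bond, frees the C18 alcohol, an excess of fluoride compensating for the carboxylic acid.

**Step 17**
Reactants: 22 18-hydroxy-13-oxo-13,14-secoabiet-7-en-14-oic acid
Product: 23 13-oxo-13,14-secoabiet-7-ene-14,18-dioic acid
Conditions: CrO3, H2SO4, H2O, acetone, 0 °C → rt
Reagents that add atoms: chromium trioxide, O=[Cr](=O)=O; water, O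
Why: Jones oxidation takes the primary neopentyl alcohol through the aldehyde hydrate to the carboxylic acid, while the ketone, the conjugated acid and the electron-poor alkene are inert to chromic acid.

**Compound list**

1 | geranyl acetate | CC(=O)OC/C=C(\C)CCC=C(C)C | starting material
2 | (2E,6E)-8-hydroxy-3,7-dimethylocta-2,6-dien-1-yl acetate | CC(=O)OC/C=C(\C)CC/C=C(\C)CO | intermediate
3 | (2E)-5-[(2S,3S)-3-(hydroxymethyl)-3-methyloxiran-2-yl]-3-methylpent-2-en-1-yl acetate | CC(=O)OC/C=C(\C)CC[C@@H]1O[C@@]1(C)CO | intermediate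
4 | (2E)-5-[(2S,3S)-3-(tert-butyldiphenylsilyloxymethyl)-3-methyloxiran-2-yl]-3-methylpent-2-en-1-yl acetate | CC(=O)OC/C=C(\C)CC[C@@H]1O[C@@]1(C)CO[Si](c1ccccc1)(c1ccccc1)C(C)(C)C | intermediate
5 | (2E)-5-[(2S,3S)-3-(tert-butyldiphenylsilyloxymethyl)-3-methyloxiran-2-yl]-3-methylpent-2-en-1-ol | OC/C=C(\C)CC[C@@H]1O[C@@]1(C)CO[Si](c1ccccc1)(c1ccccc1)C(C)(C)C | intermediate
6 | methanesulfonate of 5 (allylic mesylate, not isolated) | CS(=O)(=O)OC/C=C(\C)CC[C@@H]1O[C@@]1(C)CO[Si](c1ccccc1)(c1ccccc1)C(C)(C)C | intermediate
7 | (2E)-1-bromo-5-[(2S,3S)-3-(tert-butyldiphenylsilyloxymethyl)-3-methyloxiran-2-yl]-3-methylpent-2-ene | BrC/C=C(\C)CC[C@@H]1O[C@@]1(C)CO[Si](c1ccccc1)(c1ccccc1)C(C)(C)C | intermediate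
8 | methyl acetoacetate | COC(=O)CC(C)=O | starting material
9 | sodium lithium dianion of methyl acetoacetate (not isolated) | [Na+].[Li+].COC([O-])=CC([O-])=C | intermediate
10 | methyl (6E)-9-[(2S,3S)-3-(tert-butyldiphenylsilyloxymethyl)-3-methyloxiran-2-yl]-7-methyl-3-oxonon-6-enoate | COC(=O)CC(=O)CC/C=C(\C)CC[C@@H]1O[C@@]1(C)CO[Si](c1ccccc1)(c1ccccc1)C(C)(C)C | intermediate
11 | methyl 4α-(tert-butyldiphenylsilyloxymethyl)-3β-hydroxy-4β,10β-dimethyl-8-oxo-5α-decalin-9β-carboxylate | COC(=O)[C@H]1C(=O)CC[C@@H]2[C@]1(C)CC[C@H](O)[C@@]2(C)CO[Si](c1ccccc1)(c1ccccc1)C(C)(C)C | intermediate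
12 | methyl acrylate | C=CC(=O)OC | starting material
13 | methyl 4α-(tert-butyldiphenylsilyloxymethyl)-3β-hydroxy-9α-(3-methoxy-3-oxopropyl)-4β,10β-dimethyl-8-oxo-5α-decalin-9β-carboxylate | COC(=O)CC[C@]1(C(=O)OC)C(=O)CC[C@@H]2[C@]1(C)CC[C@H](O)[C@@]2(C)CO[Si](c1ccccc1)(c1ccccc1)C(C)(C)C | intermediate
14 | methyl 3-[4α-(tert-butyldiphenylsilyloxymethyl)-3β-hydroxy-4β,10β-dimethyl-8-oxo-5α-decalin-9β-yl]propanoate | COC(=O)CC[C@H]1C(=O)CC[C@@H]2[C@]1(C)CC[C@H](O)[C@@]2(C)CO[Si](c1ccccc1)(c1ccccc1)C(C)(C)C | intermediate
15 | methyl 3-[4α-(tert-butyldiphenylsilyloxymethyl)-3β-(imidazol-1-ylthiocarbonyloxy)-4β,10β-dimethyl-8-oxo-5α-decalin-9β-yl]propanoate | COC(=O)CC[C@H]1C(=O)CC[C@@H]2[C@]1(C)CC[C@H](OC(=S)n1ccnc1)[C@@]2(C)CO[Si](c1ccccc1)(c1ccccc1)C(C)(C)C | intermediate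
16 | methyl 3-[4α-(tert-butyldiphenylsilyloxymethyl)-4β,10β-dimethyl-8-oxo-5α-decalin-9β-yl]propanoate | COC(=O)CC[C@H]1C(=O)CC[C@@H]2[C@]1(C)CCC[C@@]2(C)CO[Si](c1ccccc1)(c1ccccc1)C(C)(C)C | intermediate
17 | potassium C7 enolate of 16 (not isolated) | [K+].COC(=O)CC[C@H]1C([O-])=CC[C@@H]2[C@]1(C)CCC[C@@]2(C)CO[Si](c1ccccc1)(c1ccccc1)C(C)(C)C | intermediate
18 | methyl 3-[4α-(tert-butyldiphenylsilyloxymethyl)-4β,10β-dimethyl-8-(trifluoromethylsulfonyloxy)-5α-octal-7-en-9β-yl]propanoate | COC(=O)CC[C@H]1C(OS(=O)(=O)C(F)(F)F)=CC[C@@H]2[C@]1(C)CCC[C@@]2(C)CO[Si](c1ccccc1)(c1ccccc1)C(C)(C)C | intermediate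
19 | 3-[4α-(tert-butyldiphenylsilyloxymethyl)-4β,10β-dimethyl-8-(trifluoromethylsulfonyloxy)-5α-octal-7-en-9β-yl]-N-methoxy-N-methylpropanamide | CON(C)C(=O)CC[C@H]1C(OS(=O)(=O)C(F)(F)F)=CC[C@@H]2[C@]1(C)CCC[C@@]2(C)CO[Si](c1ccccc1)(c1ccccc1)C(C)(C)C | intermediate
20 | 1-[4α-(tert-butyldiphenylsilyloxymethyl)-4β,10β-dimethyl-8-(trifluoromethylsulfonyloxy)-5α-octal-7-en-9β-yl]-4-methylpentan-3-one | CC(C)C(=O)CC[C@H]1C(OS(=O)(=O)C(F)(F)F)=CC[C@@H]2[C@]1(C)CCC[C@@]2(C)CO[Si](c1ccccc1)(c1ccccc1)C(C)(C)C | intermediate
21 | 18-(tert-butyldiphenylsilyloxy)-13-oxo-13,14-secoabiet-7-en-14-oic acid | CC(C)C(=O)CC[C@H]1C(C(=O)O)=CC[C@@H]2[C@]1(C)CCC[C@@]2(C)CO[Si](c1ccccc1)(c1ccccc1)C(C)(C)C | intermediate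
22 | 18-hydroxy-13-oxo-13,14-secoabiet-7-en-14-oic acid | CC(C)C(=O)CC[C@H]1C(C(=O)O)=CC[C@@H]2[C@]1(C)CCC[C@@]2(C)CO | intermediate
23 | 13-oxo-13,14-secoabiet-7-ene-14,18-dioic acid (CNP0333046.1) | CC(C)C(=O)CC[C@H]1C(C(=O)O)=CC[C@@H]2[C@]1(C)CCC[C@@]2(C)C(=O)O | target

**Step count**

Total: 17 steps. Longest linear sequence: 17 steps (1 → 23); methyl acetoacetate 8 and methyl acrylate 12 enter as purchased.

**Steps most likely to fail**

Step 7. The silyloxymethyl group withdraws electron density from C4, so ionisation of the epoxide may be slow. Lewis-acid-induced hydride shift to a C3 ketone, interruption of the cascade after ring A, or O-capture of the C10 cation by the chelated enol could then compete with the bicyclisation. The fallback sets out from 10. O-silylation of its sodium enolate (NaH, TBSCl, THF, 0 °C) should give methyl (2Z,6E)-3-(tert-butyldimethylsilyloxy)-9-[(2S,3S)-3-(tert-butyldiphenylsilyloxymethyl)-3-methyloxiran-2-yl]-7-methylnona-2,6-dienoate F1. This is a neutral, non-chelating and more π-nucleophilic enol silyl ether terminator of the kind established for MeAlCl2-promoted epoxy-polyene cyclisations. Its cyclisation (MeAlCl2, CH2Cl2, −78 °C) and an aqueous acidic work-up, which removes the silyl group from the C8 oxygen, come back to the route at 11.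

Step 8. The conjugate addition has to create a quaternary C9 beside the quaternary C10, so C–C bond formation may be slow and reversal of the addition or consumption of the acrylate by oligomerisation may prevail. The fallback sets out from 10 and attaches the propanoate arm before the rings exist. Michael addition of the unhindered C9 methylene of 10 to one equivalent of methyl acrylate (K2CO3, acetone, rt) should give dimethyl 2-[(4E)-7-[(2S,3S)-3-(tert-butyldiphenylsilyloxymethyl)-3-methyloxiran-2-yl]-5-methylhept-4-enoyl]pentanedioate F2. Its MeAlCl2-promoted cyclisation through the tetrasubstituted chelated enol forms the C9 quaternary centre intramolecularly, with the ester trans to C7 ending equatorial, and comes back to the route at 13.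

Step 13 (and, for the same reason, step 14). The magnesium amide or the Grignard reagent may attack the sulfonyl group of the enol triflate, cleaving the S–O bond and returning the C8 enolate. The fallback sets out from 18 and carbonylates first. Hydroxycarbonylation under the conditions of step 15 should give 18-(tert-butyldiphenylsilyloxy)-13-methoxy-13-oxo-14,15,16,17... more simply, the acid ester 3-[8-carboxy-4α-(tert-butyldiphenylsilyloxymethyl)-4β,10β-dimethyl-5α-octal-7-en-9β-yl]propanoic acid methyl ester F3. With the acid masked in the flask as its unreactive magnesium carboxylate, MeNH(OMe)·HCl and excess iPrMgCl (THF, −20 °C) should convert the side-chain ester into the corresponding N-methoxy-N-methylamide carboxylic acid F4. Addition of iPrMgCl (THF, 0 °C) and acidic work-up then come back to the route at 21.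

**Further compounds**

F1 | step 7 | methyl (2Z,6E)-3-(tert-butyldimethylsilyloxy)-9-[(2S,3S)-3-(tert-butyldiphenylsilyloxymethyl)-3-methyloxiran-2-yl]-7-methylnona-2,6-dienoate | COC(=O)/C=C(\O[Si](C)(C)C(C)(C)C)CC/C=C(\C)CC[C@@H]1O[C@@]1(C)CO[Si](c1ccccc1)(c1ccccc1)C(C)(C)C
F2 | step 8 | dimethyl 2-[(4E)-7-[(2S,3S)-3-(tert-butyldiphenylsilyloxymethyl)-3-methyloxiran-2-yl]-5-methylhept-4-enoyl]pentanedioate (enolisable C2, both epimers) | COC(=O)CCC(C(=O)OC)C(=O)CC/C=C(\C)CC[C@@H]1O[C@@]1(C)CO[Si](c1ccccc1)(c1ccccc1)C(C)(C)C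
F3 | step 13 | methyl 3-[8-carboxy-4α-(tert-butyldiphenylsilyloxymethyl)-4β,10β-dimethyl-5α-octal-7-en-9β-yl]propanoate | COC(=O)CC[C@H]1C(C(=O)O)=CC[C@@H]2[C@]1(C)CCC[C@@]2(C)CO[Si](c1ccccc1)(c1ccccc1)C(C)(C)C
F4 | step 13 | 3-[8-carboxy-4α-(tert-butyldiphenylsilyloxymethyl)-4β,10β-dimethyl-5α-octal-7-en-9β-yl]-N-methoxy-N-methylpropanamide | CON(C)C(=O)CC[C@H]1C(C(=O)O)=CC[C@@H]2[C@]1(C)CCC[C@@]2(C)CO[Si](c1ccccc1)(c1ccccc1)C(C)(C)C
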